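Ring C is built first and ring A is grown onto it. Everything rests on cutting C2–C3 and O1–C8a. Ring C (O1, C2, C3, C4, C4a, C8a) is a 2-aryl-3-oxy-2,3-dihydropyran-4-one, the formal cycloadduct of the ring B aldehyde and a 1-alkoxy-3,4-bis(silyloxy)butadiene. In one operation Ti(OiPr)4/(S)-BINOL joins O-TBS vanillin to the (1E,3Z)-1-ethoxy-3-OTMS-4-OTBS diene and closes ring C. It sets C2 by catalyst control and C3 by equilibration beside C4=O, and it converts the aldehyde oxygen into O1, so a choice between ring A phenols never arises. C4a=C8a is then armed as a vinyl sulfoxide and annulated with a prenylated vinylketene acetal (C5–C8); fluoride unmasks the target.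

Key step: step 6

Assumption: (S)-BINOL is taken to direct attack to the Si face of aldehyde 2, in line with the sense of induction known for Ti(OiPr)4/BINOL additions to aromatic aldehydes; if the sense proved opposite, (R)-BINOL would be used and nothing else would change.
Remark: from step 6 on, ring atoms carry flavonoid numbering (O1, C2, C3, C4, C4a, C5–C8, C8a). Transient stereocentres that are erased again (sulfur in 17; C4a, C5, C8, C8a in 15, 25, 26) are left unassigned.

Step 1
Reactants: 1 vanillin
Product: 2 4-(tert-butyldimethylsilyloxy)-3-methoxybenzaldehyde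
Conditions: TBSCl, imidazole, CH2Cl2, 0 °C → rt
Reagents that add atoms: tert-butyldimethylsilyl chloride, CC(C)(C)[Si](C)(C)Cl
Why: Imidazole-promoted O-silylation (silyl ether protection) of the only hydroxyl group is routine for phenols and leaves the aldehyde untouched.

Step 2
Reactants: 3 methyl glycolate
Product: 4 methyl 2-(tert-butyldimethylsilyloxy)acetate
Conditions: TBSCl, imidazole, CH2Cl2, 0 °C → rt
Reagents that add atoms: tert-butyldimethylsilyl chloride, CC(C)(C)[Si](C)(C)Cl
Why: This is the same silyl ether protection on a primary alcohol, and TBS is chosen because this oxygen becomes O3 and must survive organolithium addition, TFA, PhSCl and mCPBA before fluoride removes it.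

Step 3
Reactants: 4 methyl 2-(tert-butyldimethylsilyloxy)acetate
Product: 5 2-(tert-butyldimethylsilyloxy)-N-methoxy-N-methylacetamide
Conditions: MeNH(OMe)·HCl, i-PrMgCl, THF, −20 → 0 °C
Reagents that add atoms: N,O-dimethylhydroxylamine hydrochloride, CNOC.Cl
Why: Ester aminolysis by the magnesium amide made from the amine salt and i-PrMgCl (N-methoxy-N-methylamide formation) is fast at low temperature and does not touch the silyl ether.

Step 4
Reactants: 5 2-(tert-butyldimethylsilyloxy)-N-methoxy-N-methylacetamide; 6 (Z)-1-bromo-2-ethoxyethene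
Product: 10 (E)-1-(tert-butyldimethylsilyloxy)-4-ethoxybut-3-en-2-one, via (Z)-2-ethoxyvinyllithium 7 (not isolated), via lithium tetrahedral adduct 8 (not isolated), via (Z)-enone 9 (not isolated)
Conditions: 6, n-BuLi, Et2O, −78 °C; 5, −78 → −40 °C; AcOH, −78 °C; crude, PPTS (cat.), CH2Cl2, rt
Reagents that add atoms: none
Why: Br/Li exchange with retention gives the configurationally stable cis-vinyllithium 7, whose addition stops at chelate 8 (Weinreb ketone synthesis); because this necessarily delivers the Z enone 9, acid-catalysed bond rotation in the O-protonated vinylogous oxocarbenium ion is added to reach the more stable E isomer 10 required for the (1E)-diene.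

Step 5
Reactants: 10 (E)-1-(tert-butyldimethylsilyloxy)-4-ethoxybut-3-en-2-one
Product: 11 (1E,3Z)-4-(tert-butyldimethylsilyloxy)-1-ethoxy-3-(trimethylsilyloxy)buta-1,3-diene
Conditions: TMSOTf, Et3N, Et2O, 0 °C
Reagents that add atoms: trimethylsilyl triflate, C[Si](C)(C)OS(=O)(=O)C(F)(F)F
Why: Soft enolisation (silyl triflate/amine enol silylation) can occur only at the single enolisable CH2(OTBS) position and, as with related 4-oxygenated 1-alkoxy-3-silyloxydienes, should give the enol ether with both oxygens cis (3Z), which puts OTBS on the outside of the s-cis diene.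

Step 6
Reactants: 2 4-(tert-butyldimethylsilyloxy)-3-methoxybenzaldehyde; 11 (1E,3Z)-4-(tert-butyldimethylsilyloxy)-1-ethoxy-3-(trimethylsilyloxy)buta-1,3-diene
Product: 14 (2R,3R)-3-(tert-butyldimethylsilyloxy)-2-[4-(tert-butyldimethylsilyloxy)-3-methoxyphenyl]-2,3-dihydro-4H-pyran-4-one, via syn aldol adduct 12 (not isolated), via cis-dihydropyranone 13 (not isolated)
Conditions: (S)-BINOL (20 mol %), Ti(OiPr)4 (10 mol %), 4 Å MS, Et2O, −20 °C; then TFA, CH2Cl2, 0 °C → rt
Reagents that add atoms: none
Why: The Lewis acid formed from Ti(OiPr)4 and (S)-BINOL (tetravalent titanium) binds the aldehyde oxygen of 2, and the OTBS-bearing terminus C4 of diene 11, the most nucleophilic carbon of this push–pull diene, adds to the carbonyl carbon with transfer of the TMS group (Mukaiyama aldol mode of a formal [4+2] cycloaddition), forming C2–C3 and giving 12. The closest known reaction type is the catalytic asymmetric hetero-Diels–Alder reaction of 1-alkoxy-3-silyloxybutadienes with aromatic aldehydes under catalysts made from BINOLs and Ti(OiPr)4 or Zr(OtBu)4, which is documented also for 4-alkyl and 4-alkoxy dienes. TFA then frees the benzylic oxygen, which closes ring C by 6-endo-trig addition to the β-ethoxy enone carbon C8a and loss of ethanol (addition–elimination), forming O1–C8a. C2 is controlled by the ligand, which shields the Re face of the bound aldehyde so that Si-face attack gives 2R. C3 is expected to form mainly cis to the aryl group (13), as is usual for 4-oxygenated dienes, and is therefore placed under thermodynamic substrate control: C3–H lies α to the C4 ketone, and acid-catalysed enolisation lets OTBS settle pseudo-equatorial and trans to the pseudo-equatorial aryl group (3R), any remaining cis isomer being separated and resubmitted. The step needs enantioface selectivity (catalyst), regioselectivity (secured by the 1-ethoxy and 3-silyloxy donors, which make C4 the nucleophilic and C1 the acetal-like terminus) and integrity of C2 during equilibration, which is why acid is used instead of base, since a C3 enolate could expel the vinylogous carboxylate O1 and erase C2.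

Step 7
Reactants: 14 (2R,3R)-3-(tert-butyldimethylsilyloxy)-2-[4-(tert-butyldimethylsilyloxy)-3-methoxyphenyl]-2,3-dihydro-4H-pyran-4-one
Product: 16 (2R,3R)-3-(tert-butyldimethylsilyloxy)-2-[4-(tert-butyldimethylsilyloxy)-3-methoxyphenyl]-5-(phenylsulfanyl)-2,3-dihydro-4H-pyran-4-one, via chloro sulfide adduct 15 (not isolated)
Conditions: PhSCl, CH2Cl2, −78 °C; Et3N, −78 → 0 °C
Reagents that add atoms: benzenesulfenyl chloride, ClSc1ccccc1
Why: This is electrophilic sulfenylation by addition–elimination: C4a is the nucleophilic β-carbon of the O1–C8a=C4a enol ether, so PhSCl adds across this bond to give 15 and Et3N removes the doubly activated C4a–H with loss of chloride (E1cB), while ring B is too weakly activated to react with PhSCl without a Lewis acid and C2 and C3 are untouched in the cold.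

Step 8
Reactants: 16 (2R,3R)-3-(tert-butyldimethylsilyloxy)-2-[4-(tert-butyldimethylsilyloxy)-3-methoxyphenyl]-5-(phenylsulfanyl)-2,3-dihydro-4H-pyran-4-one
Product: 17 (2R,3R)-3-(tert-butyldimethylsilyloxy)-2-[4-(tert-butyldimethylsilyloxy)-3-methoxyphenyl]-5-(phenylsulfinyl)-2,3-dihydro-4H-pyran-4-one (both sulfur epimers)
Conditions: mCPBA (1.0 equiv), CH2Cl2, −78 → −40 °C
Reagents that add atoms: 3-chloroperbenzoic acid, OOC(=O)c1cccc(Cl)c1
Why: Sulfide-to-sulfoxide oxidation with one equivalent of peracid in the cold is much faster than epoxidation of the acceptor-substituted C4a=C8a bond or sulfone formation, and the sulfur stereocentre is irrelevant because sulfur is expelled in step 12.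

Step 9
Reactants: 18 methyl acetoacetate; 19 prenyl bromide (1-bromo-3-methylbut-2-ene)
Product: 21 methyl 7-methyl-3-oxooct-6-enoate, via acetoacetate dianion 20 (not isolated)
Conditions: NaH, THF, 0 °C; n-BuLi, 0 °C; 19, 0 °C → rt; aq. HCl
Reagents that add atoms: none
Why: In the γ-alkylation of the acetoacetate dianion, the terminal and more basic carbanion of 20 reacts selectively with the primary allylic bromide by SN2.

Step 10
Reactants: 21 methyl 7-methyl-3-oxooct-6-enoate
Product: 22 methyl (2E)-3-methoxy-7-methylocta-2,6-dienoate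
Conditions: HC(OMe)3, p-TsOH·H2O (cat.), MeOH, rt
Reagents that add atoms: trimethyl orthoformate, COC(OC)OC
Why: Acid-catalysed ketalisation and loss of methanol (enol ether formation from a β-keto ester) gives the conjugated, thermodynamically preferred E β-methoxy enoate, and the trisubstituted alkene is inert to a catalytic sulfonic acid at room temperature.

Step 11
Reactants: 22 methyl (2E)-3-methoxy-7-methylocta-2,6-dienoate
Product: 24 (3Z)-1,3-dimethoxy-7-methyl-1-(trimethylsilyloxy)octa-1,3,6-triene, via lithium dienolate 23 (not isolated)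
Conditions: LiN(i-Pr)2 (LDA), THF, −78 °C; TMSCl, −78 °C → rt
Reagents that add atoms: trimethylsilyl chloride, C[Si](C)(C)Cl
Why: Kinetic γ-deprotonation of the E enoate (its C4 methylene lies cis to the ester) and O-silylation of dienolate 23 is the standard preparation of mixed vinylketene acetals; the chain takes the outward 3Z position to avoid the ketene acetal terminus, and the C1=C2 geometry has no consequence.

Step 12
Reactants: 17 (2R,3R)-3-(tert-butyldimethylsilyloxy)-2-[4-(tert-butyldimethylsilyloxy)-3-methoxyphenyl]-5-(phenylsulfinyl)-2,3-dihydro-4H-pyran-4-one; 24 (3Z)-1,3-dimethoxy-7-methyl-1-(trimethylsilyloxy)octa-1,3,6-triene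
Product: 27 (2R,3R)-3-(tert-butyldimethylsilyloxy)-2-[4-(tert-butyldimethylsilyloxy)-3-methoxyphenyl]-5-hydroxy-7-methoxy-8-(3-methylbut-2-enyl)chroman-4-one, via sulfinyl cycloadduct 25 (not isolated), via dihydroarene ketal 26 (not isolated)
Conditions: 24 (3 equiv), toluene, rt → 80 °C; then 0.5 M HCl, THF, 0 °C
Reagents that add atoms: none
Why: Proposed new method: the sulfinyl group and the C4 ketone both sit on C4a, so they lower the LUMO of C4a=C8a and make C8a its only electrophilic terminus, hence the nucleophilic, prenyl-bearing C4 terminus of 24 should bond to C8a and the ketene acetal carbon to C4a in a strongly asynchronous normal-demand Diels–Alder reaction; in adduct 25 sulfur and C8a–H are cis, so thermal sulfoxide syn elimination restores C4a=C8a (26), and mild acid removes methanol and the TMS group to aromatise ring A with 5-OH, 7-OMe and 8-prenyl in place under conditions that leave C2 and C3 alone; the closest known reaction types are the cycloaddition–elimination–aromatisation of such vinylketene acetals with halo- and sulfinylquinones and the Diels–Alder reactions of 2-sulfinylcycloalkenones and of 3-formyl- or 3-cyanochromones with silyloxydienes, whereas a 5-sulfinyl-2,3-dihydropyran-4-one has not been used in this way.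

Step 13
Reactants: 27 (2R,3R)-3-(tert-butyldimethylsilyloxy)-2-[4-(tert-butyldimethylsilyloxy)-3-methoxyphenyl]-5-hydroxy-7-methoxy-8-(3-methylbut-2-enyl)chroman-4-one
Product: 28 (2R,3R)-3,5-dihydroxy-2-(4-hydroxy-3-methoxyphenyl)-7-methoxy-8-(3-methylbut-2-enyl)chroman-4-one (CNP0195184.1)
Conditions: HF·pyridine, pyridine, THF, 0 °C → rt
Reagents that add atoms: none
Why: Fluoride cleavage of both silyl ethers in a weakly acidic buffer (silyl ether deprotection) avoids the base that would open ring C through the 4'-phenoxide or epimerise C3, and chroman formation is impossible because the prenyl group is flanked by OMe at C7 and O1 at C8a.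

Compound list
1 | vanillin (4-hydroxy-3-methoxybenzaldehyde) | COc1cc(C=O)ccc1O | starting material
2 | 4-(tert-butyldimethylsilyloxy)-3-methoxybenzaldehyde | COc1cc(C=O)ccc1O[Si](C)(C)C(C)(C)C | intermediate
3 | methyl glycolate | COC(=O)CO | starting material
4 | methyl 2-(tert-butyldimethylsilyloxy)acetate | COC(=O)CO[Si](C)(C)C(C)(C)C | intermediate
5 | 2-(tert-butyldimethylsilyloxy)-N-methoxy-N-methylacetamide | CON(C)C(=O)CO[Si](C)(C)C(C)(C)C | intermediate
6 | (Z)-1-bromo-2-ethoxyethene | CCO/C=C\Br | starting material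
7 | (Z)-2-ethoxyvinyllithium (not isolated) | CCO/C=C\[Li] | intermediate
8 | lithium (Z)-1-(tert-butyldimethylsilyloxy)-4-ethoxy-2-[methoxy(methyl)amino]but-3-en-2-olate, tetrahedral adduct (not isolated) | CCO/C=C\C([O-])(CO[Si](C)(C)C(C)(C)C)N(C)OC.[Li+] | intermediate
9 | (Z)-1-(tert-butyldimethylsilyloxy)-4-ethoxybut-3-en-2-one (not isolated) | CCO/C=C\C(=O)CO[Si](C)(C)C(C)(C)C | intermediate
10 | (E)-1-(tert-butyldimethylsilyloxy)-4-ethoxybut-3-en-2-one | CCO/C=C/C(=O)CO[Si](C)(C)C(C)(C)C | intermediate
11 | (1E,3Z)-4-(tert-butyldimethylsilyloxy)-1-ethoxy-3-(trimethylsilyloxy)buta-1,3-diene | CCO/C=C/C(O[Si](C)(C)C)=C/O[Si](C)(C)C(C)(C)C | intermediate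
12 | (1E,4S,5R)-4-(tert-butyldimethylsilyloxy)-5-[4-(tert-butyldimethylsilyloxy)-3-methoxyphenyl]-1-ethoxy-5-(trimethylsilyloxy)pent-1-en-3-one, syn aldol adduct (not isolated) | COc1cc([C@@H](O[Si](C)(C)C)[C@H](O[Si](C)(C)C(C)(C)C)C(=O)/C=C/OCC)ccc1O[Si](C)(C)C(C)(C)C | intermediate
13 | (2R,3S)-3-(tert-butyldimethylsilyloxy)-2-[4-(tert-butyldimethylsilyloxy)-3-methoxyphenyl]-2,3-dihydro-4H-pyran-4-one, cis isomer (not isolated) | COc1cc([C@H]2OC=CC(=O)[C@H]2O[Si](C)(C)C(C)(C)C)ccc1O[Si](C)(C)C(C)(C)C | intermediate
14 | (2R,3R)-3-(tert-butyldimethylsilyloxy)-2-[4-(tert-butyldimethylsilyloxy)-3-methoxyphenyl]-2,3-dihydro-4H-pyran-4-one, trans isomer | COc1cc([C@H]2OC=CC(=O)[C@@H]2O[Si](C)(C)C(C)(C)C)ccc1O[Si](C)(C)C(C)(C)C | intermediate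
15 | (2R,3R)-3-(tert-butyldimethylsilyloxy)-2-[4-(tert-butyldimethylsilyloxy)-3-methoxyphenyl]-6-chloro-5-(phenylsulfanyl)tetrahydropyran-4-one (not isolated) | COc1cc([C@H]2OC(Cl)C(Sc3ccccc3)C(=O)[C@@H]2O[Si](C)(C)C(C)(C)C)ccc1O[Si](C)(C)C(C)(C)C | intermediate
16 | (2R,3R)-3-(tert-butyldimethylsilyloxy)-2-[4-(tert-butyldimethylsilyloxy)-3-methoxyphenyl]-5-(phenylsulfanyl)-2,3-dihydro-4H-pyran-4-one | COc1cc([C@H]2OC=C(Sc3ccccc3)C(=O)[C@@H]2O[Si](C)(C)C(C)(C)C)ccc1O[Si](C)(C)C(C)(C)C | intermediate
17 | (2R,3R)-3-(tert-butyldimethylsilyloxy)-2-[4-(tert-butyldimethylsilyloxy)-3-methoxyphenyl]-5-(phenylsulfinyl)-2,3-dihydro-4H-pyran-4-one, both sulfur epimers | COc1cc([C@H]2OC=C(S(=O)c3ccccc3)C(=O)[C@@H]2O[Si](C)(C)C(C)(C)C)ccc1O[Si](C)(C)C(C)(C)C | intermediate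
18 | methyl acetoacetate | COC(=O)CC(C)=O | starting material
19 | prenyl bromide (1-bromo-3-methylbut-2-ene) | CC(C)=CCBr | starting material
20 | sodium lithium dianion of methyl acetoacetate (not isolated) | COC([O-])=CC([O-])=C.[Na+].[Li+] | intermediate
21 | methyl 7-methyl-3-oxooct-6-enoate | COC(=O)CC(=O)CCC=C(C)C | intermediate
22 | methyl (2E)-3-methoxy-7-methylocta-2,6-dienoate | COC(=O)/C=C(/OC)CCC=C(C)C | intermediate
23 | lithium (3Z)-1,3-dimethoxy-7-methylocta-1,3,6-trien-1-olate (not isolated) | COC([O-])=C/C(OC)=C/CC=C(C)C.[Li+] | intermediate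
24 | (3Z)-1,3-dimethoxy-7-methyl-1-(trimethylsilyloxy)octa-1,3,6-triene | COC(O[Si](C)(C)C)=C/C(OC)=C/CC=C(C)C | intermediate
25 | (2R,3R)-3-(tert-butyldimethylsilyloxy)-2-[4-(tert-butyldimethylsilyloxy)-3-methoxyphenyl]-5,7-dimethoxy-8-(3-methylbut-2-enyl)-4a-(phenylsulfinyl)-5-(trimethylsilyloxy)-2,3,4a,5,8,8a-hexahydrochromen-4-one (not isolated) | COc1cc([C@H]2OC3C(CC=C(C)C)C(OC)=CC(OC)(O[Si](C)(C)C)C3(S(=O)c4ccccc4)C(=O)[C@@H]2O[Si](C)(C)C(C)(C)C)ccc1O[Si](C)(C)C(C)(C)C | intermediate
26 | (2R,3R)-3-(tert-butyldimethylsilyloxy)-2-[4-(tert-butyldimethylsilyloxy)-3-methoxyphenyl]-5,7-dimethoxy-8-(3-methylbut-2-enyl)-5-(trimethylsilyloxy)-2,3,5,8-tetrahydrochromen-4-one (not isolated) | COc1cc([C@H]2OC3=C(C(=O)[C@@H]2O[Si](C)(C)C(C)(C)C)C(OC)(O[Si](C)(C)C)C=C(OC)C3CC=C(C)C)ccc1O[Si](C)(C)C(C)(C)C | intermediate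
27 | (2R,3R)-3-(tert-butyldimethylsilyloxy)-2-[4-(tert-butyldimethylsilyloxy)-3-methoxyphenyl]-5-hydroxy-7-methoxy-8-(3-methylbut-2-enyl)chroman-4-one | COc1cc([C@H]2Oc3c(CC=C(C)C)c(OC)cc(O)c3C(=O)[C@@H]2O[Si](C)(C)C(C)(C)C)ccc1O[Si](C)(C)C(C)(C)C | intermediate
28 | (2R,3R)-3,5-dihydroxy-2-(4-hydroxy-3-methoxyphenyl)-7-methoxy-8-(3-methylbut-2-enyl)chroman-4-one | COc1cc([C@H]2Oc3c(CC=C(C)C)c(OC)cc(O)c3C(=O)[C@@H]2O)ccc1O | target

Total step count: 13.
Longest linear sequence: 9 steps (2, 3, 4, 5, 6, 7, 8, 12, 13).

Steps most likely to fail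

1. Step 12 (the labelled step).
- What may go wrong: donation from O1 may leave C4a=C8a too unreactive, so that the ketene acetal decays before it adds. The sulfinyl enone may instead react as an oxadiene in an inverse-demand hetero-cycloaddition. Addition may stop after C8–C8a bond formation through silyl transfer. The C4a carbanion of a stepwise pathway may expel O1 and open ring C.
- Fallback: ring A is closed one bond at a time with known reactions. It sets out from 14 and 24, so that steps 7 and 8 are dropped, and comes back to the route at 27. A BF3·OEt2-promoted vinylogous Mukaiyama–Michael addition of 24 to enone 14 (CH2Cl2, −78 °C) forms C8–C8a and gives, after aqueous work-up, the tetrahydropyranone enoate F1. This reaction type is established for silyl ketene acetals and 2-substituted 2,3-dihydropyran-4-ones. Dieckmann condensation (LiN(SiMe3)2, THF, −78 → 0 °C) forms C4a–C5 and gives the bicyclic 1,3-diketone F2. Selenenylation of its acidic C4a position (PhSeCl, pyridine, CH2Cl2, 0 °C) gives the selenide F3, and H2O2 (CH2Cl2, 0 °C) converts it into the selenoxide F4. Selenoxide syn elimination toward C8a–H, followed by enolisation, aromatises ring A and delivers 27.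

2. Step 6.
- What may go wrong: turnover may be slow with an electron-rich aldehyde and a 4-substituted diene. Enantioface selection may be insufficient. The C3 equilibration may be slow or poorly biased. C2 may erode through acid-induced C2–O1 ionisation.
- Fallback: the same two ring bonds are formed, but the two stereocentres are set in separate events. It sets out from 2 and comes back at 14. The same Ti(OiPr)4/(S)-BINOL protocol is run with commercial (E)-1-methoxy-3-(trimethylsilyloxy)buta-1,3-diene, the best documented partner of this catalyst, and gives the 3-unsubstituted dihydropyranone F5. TBSOTf/Et3N (CH2Cl2, 0 °C) gives the 4-silyloxy-2H-pyran F6. Rubottom oxidation (dimethyldioxirane, acetone/CH2Cl2, −78 °C) delivers oxygen to C3 on the face opposite the C2 aryl group. Silyl migration from O4 to O3 then gives trans-configured 14 under kinetic substrate control, so no equilibration is needed.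

3. Step 7.
- What may go wrong: ring B may be sulfenylated in competition, the chloro adduct may hydrolyse at C8a before elimination, or the amine may epimerise C3.
- Fallback: the C–S bond is made by cross-coupling instead of electrophilic sulfenylation. It sets out from 14 and comes back at 16. α-Iodination of the enone (I2, pyridine, CH2Cl2, rt) gives the 5-iodo-dihydropyranone F7. Palladium-catalysed C–S coupling (PhSH, Pd2(dba)3, Xantphos, i-Pr2NEt, 1,4-dioxane, 80 °C) then gives 16.

Further compounds
F1 | step 12 | methyl (2E)-4-{(5R,6R)-5-(tert-butyldimethylsilyloxy)-6-[4-(tert-butyldimethylsilyloxy)-3-methoxyphenyl]-4-oxotetrahydropyran-2-yl}-3-methoxy-7-methylocta-2,6-dienoate | COc1cc([C@H]2OC(CC(=O)[C@@H]2O[Si](C)(C)C(C)(C)C)C(CC=C(C)C)/C(OC)=C\C(=O)OC)ccc1O[Si](C)(C)C(C)(C)C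
F2 | step 12 | (2R,3R)-3-(tert-butyldimethylsilyloxy)-2-[4-(tert-butyldimethylsilyloxy)-3-methoxyphenyl]-7-methoxy-8-(3-methylbut-2-enyl)-2,3,8,8a-tetrahydrochromene-4,5(4aH)-dione | COc1cc([C@H]2OC3C(CC=C(C)C)C(OC)=CC(=O)C3C(=O)[C@@H]2O[Si](C)(C)C(C)(C)C)ccc1O[Si](C)(C)C(C)(C)C
F3 | step 12 | 4a-(phenylselanyl) derivative of F2 | COc1cc([C@H]2OC3C(CC=C(C)C)C(OC)=CC(=O)C3([Se]c4ccccc4)C(=O)[C@@H]2O[Si](C)(C)C(C)(C)C)ccc1O[Si](C)(C)C(C)(C)C
F4 | step 12 | 4a-(phenylseleninyl) derivative of F2 | COc1cc([C@H]2OC3C(CC=C(C)C)C(OC)=CC(=O)C3([Se](=O)c4ccccc4)C(=O)[C@@H]2O[Si](C)(C)C(C)(C)C)ccc1O[Si](C)(C)C(C)(C)C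
F5 | step 6 | (2S)-2-[4-(tert-butyldimethylsilyloxy)-3-methoxyphenyl]-2,3-dihydro-4H-pyran-4-one | COc1cc([C@H]2OC=CC(=O)C2)ccc1O[Si](C)(C)C(C)(C)C
F6 | step 6 | (2S)-4-(tert-butyldimethylsilyloxy)-2-[4-(tert-butyldimethylsilyloxy)-3-methoxyphenyl]-2H-pyran | COc1cc([C@H]2OC=CC(O[Si](C)(C)C(C)(C)C)=C2)ccc1O[Si](C)(C)C(C)(C)C
F7 | step 7 | (2R,3R)-3-(tert-butyldimethylsilyloxy)-2-[4-(tert-butyldimethylsilyloxy)-3-methoxyphenyl]-5-iodo-2,3-dihydro-4H-pyran-4-one | COc1cc([C@H]2OC=C(I)C(=O)[C@@H]2O[Si](C)(C)C(C)(C)C)ccc1O[Si](C)(C)C(C)(C)C
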